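The α-methylene-γ-butyrolactone (ring O–C14–C1–C15–C16, cembrane numbering) is disconnected as a formal [3+2] union of the C14–C1–C15 unit with CO2. In the key step a C15 methyl ketone trisylhydrazone is converted into the C15 vinyllithium, which captures CO2 (C15–C16). The carboxylate then opens the adjacent trans-13,14-vinyl epoxide 5-exo at C14 with inversion (O–C14) and releases the C13 hydroxyl. This exploits the anti C13–O/C14–O pair beside C1 and the trans ring fusion. The precursor is a 14-membered carbocyclic bis-epoxide assembled from farnesol and ethyl (R)-3-hydroxybutanoate, whose carbinol first controls C1 and later becomes C15.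

Key step: step 12

Remark: cembrane numbering is used throughout (C1 = ring carbon bearing the C15 side chain, C16 = lactone carbonyl, C17 = exocyclic methylene, C18–C20 = methyls on C4, C8, C12). Isomerically pure (2E,6E)-farnesol is assumed.

Step 1
Reactants: 1 (2E,6E)-farnesol
Product: 2 (2S,3S)-2,3-epoxyfarnesol
Conditions: Ti(OiPr)4 (cat.), L-(+)-diethyl tartrate (cat.), t-BuOOH, 4 Å MS, CH2Cl2, −20 °C
Reagents that add atoms: tert-butyl hydroperoxide, CC(C)(C)OO
Why: Sharpless asymmetric epoxidation: the allylic hydroxyl binds the Ti–tartrate catalyst, so only the 2,3-alkene reacts, and L-(+)-tartrate directs oxygen to the face that gives the (2S,3S)-epoxide (future C3 and C4).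

Step 2
Reactants: 2 (2S,3S)-2,3-epoxyfarnesol
Product: 3 epoxyfarnesyl iodide, (2S,3R)-2-[(3E)-4,8-dimethylnona-3,7-dienyl]-3-(iodomethyl)-2-methyloxirane
Conditions: I2, PPh3, imidazole, CH2Cl2, 0 °C
Reagents that add atoms: iodine, II
Why: Appel-type iodination of the primary alcohol under buffered conditions leaves the oxirane and both of its stereocentres untouched (only the CIP label of the CH carbon changes).

Step 3
Reactants: 3 epoxyfarnesyl iodide; 4 ethyl (R)-3-hydroxybutanoate
Product: 6 ethyl (2R,3R)-3-hydroxy-2-{[(2S,3S)-3-[(3E)-4,8-dimethylnona-3,7-dienyl]-3-methyloxiran-2-yl]methyl}butanoate, via dilithio dianion 5 (not isolated)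
Conditions: 4, LDA (2.1 equiv), THF, −78 to −20 °C; then 3, DMPU, −78 to −10 °C; AcOH quench at −78 °C
Reagents that add atoms: none
Why: Fráter–Seebach alkylation: the chelated alkoxide–enolate dianion takes up the primary iodide (SN2, C1–C2 bond) on the face away from the carbinol methyl group, which sets C1 (2R) anti to the C15 carbinol.

Step 4
Reactants: 6 the β-hydroxy ester
Product: 7 tert-butyldimethylsilyl ether of 6 (C15–OTBS, all stereocentres as in 6)
Conditions: TBSCl, imidazole, DMAP (cat.), DMF, rt
Reagents that add atoms: tert-butyldimethylsilyl chloride, C[Si](C)(Cl)C(C)(C)C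
Why: Standard silylation under non-Lewis-acidic conditions masks the carbinol against retro-aldol and oxidation chemistry without touching the epoxide.

Step 5
Reactants: 7 the silyl ether
Product: 8 terminal (E)-allylic alcohol (C13–OH; side chain now (3E,7E)-9-hydroxy-4,8-dimethylnona-3,7-dienyl)
Conditions: SeO2 (cat.), salicylic acid (cat.), t-BuOOH, CH2Cl2, 0 °C to rt, stopped at partial conversion
Reagents that add atoms: tert-butyl hydroperoxide, CC(C)(C)OO
Why: Riley allylic oxidation (ene reaction, then [2,3]-shift) prefers the (E)-methyl group of the terminal isopropylidene unit of oligoprenyl chains and keeps the 11E geometry.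

Step 6
Reactants: 8 the allylic alcohol
Product: 9 (E)-allylic bromide (C13–Br)
Conditions: CBr4, PPh3, CH2Cl2, −20 °C
Reagents that add atoms: carbon tetrabromide, BrC(Br)(Br)Br
Why: Appel bromination of the only free hydroxyl is neutral and fast at low temperature, so ester, silyl ether and epoxide survive; it is placed before the aldehyde exists to avoid dibromo-olefination.

Step 7
Reactants: 9 the bromo ester
Product: 10 (2R,3R)-2-{[(2S,3S)-3-[(3E,7E)-9-bromo-4,8-dimethylnona-3,7-dienyl]-3-methyloxiran-2-yl]methyl}-3-(tert-butyldimethylsilyloxy)butanal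
Conditions: DIBAL-H (1.1 equiv), toluene, −78 °C; Rochelle salt work-up
Reagents that add atoms: none
Why: Partial DIBAL-H reduction stops at the aluminium hemiacetal of the α-branched ester at −78 °C and releases the C14 aldehyde on work-up without base, so C1 is not epimerised.

Step 8
Reactants: 10 the bromo aldehyde
Product: 13 (1S,3S,4S,7E,11E,13S,14S,15R)-15-(tert-butyldimethylsilyloxy)-3,4:13,14-diepoxy-16-norcembra-7,11-diene, via sulfonium bromide 11 (not isolated), via sulfonium ylide 12 (not isolated)
Conditions: tetrahydrothiophene (excess), Cs2CO3, MeCN–t-BuOH, slow addition of 10 (high dilution), rt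
Reagents that add atoms: none
Why: Proposed new method: tetrahydrothiophene is alkylated at C13, carbonate forms the semi-stabilised allylic ylide, its C13 adds to the C14 aldehyde and the anti betaine collapses (3-exo-tet loss of the sulfide) to the trans-vinyl epoxide while the 14-membered ring closes; the Felkin–Anh face of the anti-α-alkyl-β-silyloxy aldehyde (large group = C15 branch, reinforced by the 1,3-polar effect) should set C14 (S) and the trans preference of allylic ylides then sets C13 (S); the closest known reaction type is the intermolecular Corey–Chaykovsky epoxidation of aldehydes with allylic sulfonium ylides made in situ from allylic halide, sulfide and base, together with its intramolecular use for small rings.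

Step 9
Reactants: 13 the macrocyclic silyl ether
Product: 14 (1R,3S,4S,7E,11E,13S,14S,15R)-3,4:13,14-diepoxy-16-norcembra-7,11-dien-15-ol
Conditions: TBAF, THF, 0 °C to rt
Reagents that add atoms: none
Why: Fluoride desilylation is neutral to both oxiranes, and the freed C15 alkoxide has only disfavoured 4-exo or 5-endo paths to the neighbouring epoxide.

Step 10
Reactants: 14 the C15 alcohol
Product: 15 (1S,3S,4S,7E,11E,13S,14S)-3,4:13,14-diepoxy-16-norcembra-7,11-dien-15-one (C15 methyl ketone)
Conditions: Dess–Martin periodinane, NaHCO3, CH2Cl2, 0 °C; used without chromatography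
Reagents that add atoms: none
Why: Buffered Dess–Martin oxidation removes the now superfluous C15 stereocentre under conditions mild enough to avoid enolisation at C1 and β-opening of the 13,14-epoxide.

Step 11
Reactants: 15 the methyl ketone
Product: 16 (E)-2,4,6-triisopropylbenzenesulfonylhydrazone of 15
Conditions: 2,4,6-triisopropylbenzenesulfonohydrazide, 4 Å MS, THF, rt
Reagents that add atoms: 2,4,6-triisopropylbenzenesulfonohydrazide, NNS(=O)(=O)c1c(C(C)C)cc(C(C)C)cc1C(C)C
Why: Acid-free hydrazone condensation of an unhindered methyl ketone places the sulfonamide nitrogen anti to the branched C1 side (E), which removes the acidity at C1 and prepares the directed deprotonation.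

Step 12
Reactants: 16 the trisylhydrazone
Product: 20 (1R,3S,4S,7E,11E,13S,14R)-3,4-epoxy-13-hydroxycembra-7,11,15(17)-trien-16,14-olide, via hydrazone dianion 17 (not isolated), via vinyllithium 18 (not isolated), via lithium acrylate 19 (not isolated)
Conditions: n-BuLi (2.1 equiv), TMEDA, THF, −78 to 0 °C; CO2, −78 °C to rt; DMF, 50 °C under CO2; AcOH quench
Reagents that add atoms: carbon dioxide, O=C=O
Why: Two equivalents of n-BuLi remove the N–H and, syn to the sulfonamide nitrogen of the (E)-hydrazone, one C17 methyl proton; on warming the dianion loses sulfinate and N2 (Shapiro reaction) to give the C15 vinyllithium, which adds to CO2 and forges C15–C16. The lithium acrylate then attacks C14 of the Li+-activated 13,14-epoxide from the face opposite to the oxirane oxygen, closing the γ-lactone in a 5-exo-tet mode and forging O–C14. The closest known reaction types are the Shapiro–carboxylation route from trisylhydrazones to α-methylene lactones and the lactonisation of γ,δ-epoxy carboxylates. C14 is set by SN2 inversion of the (14S)-oxirane carbon to 14R, C13 keeps its C–O bond (13S) and C1 is untouched, so the trans ring fusion and the anti C13–O/C14–O relation follow from the trans-epoxide. The step needs methyl over C1–H deprotonation (secured by hydrazone geometry and sterics), C14 over allylic C13 attack (secured by non-acidic conditions and the 5-exo over 6-endo preference) and the 13,14- over the 3,4-epoxide (5-exo over 6-exo at the neopentyl-like C3). The CO2 atmosphere masks the liberated C13 alkoxide as a carbonate, which should suppress translactonisation and conjugate addition to the new methylene lactone.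

Step 13
Reactants: 20 the epoxy hydroxy lactone
Product: 21 (1R,3S,4R,7E,11E,13S,14R)-3,4,13-trihydroxycembra-7,11,15(17)-trien-16,14-olide
Conditions: HClO4 (cat.), THF–H2O, 0 °C
Reagents that add atoms: water, O
Why: Acid-catalysed epoxide hydrolysis (borderline SN2): water attacks the tertiary C4 with inversion (4S oxirane carbon to 4R carbinol) while the C3–O bond is retained (3S), which gives the anti 3,4-diol.

Step 14
Reactants: 21 the triol
Product: 22 Crassocolide B
Conditions: Ac2O, pyridine, DMAP (cat.), CH2Cl2, 0 °C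
Reagents that add atoms: acetic anhydride, CC(=O)OC(C)=O
Why: Acylation differentiates by steric class: the two secondary hydroxyls (C3, C13) are acetylated while the tertiary C4 hydroxyl stays free, and no stereocentre is touched.

Compound list
1 | (2E,6E)-farnesol | CC(C)=CCC/C(C)=C/CC/C(C)=C/CO | starting material
2 | (2S,3S)-2,3-epoxyfarnesol | OC[C@@H]1O[C@@]1(C)CC/C=C(\C)CCC=C(C)C | intermediate
3 | (2S,3R)-2-[(3E)-4,8-dimethylnona-3,7-dienyl]-3-(iodomethyl)-2-methyloxirane | IC[C@@H]1O[C@@]1(C)CC/C=C(\C)CCC=C(C)C | intermediate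
4 | ethyl (R)-3-hydroxybutanoate | CCOC(=O)C[C@@H](C)O | starting material
5 | dilithio alkoxide–enolate dianion of 4 | CCOC([O-])=C[C@@H](C)[O-].[Li+].[Li+] | intermediate
6 | ethyl (2R,3R)-3-hydroxy-2-{[(2S,3S)-3-[(3E)-4,8-dimethylnona-3,7-dienyl]-3-methyloxiran-2-yl]methyl}butanoate | CCOC(=O)[C@@H]([C@@H](C)O)C[C@@H]1O[C@@]1(C)CC/C=C(\C)CCC=C(C)C | intermediate
7 | TBS ether of 6 | CCOC(=O)[C@@H]([C@@H](C)O[Si](C)(C)C(C)(C)C)C[C@@H]1O[C@@]1(C)CC/C=C(\C)CCC=C(C)C | intermediate
8 | terminal (E)-allylic alcohol of 7 (C13–OH) | CCOC(=O)[C@@H]([C@@H](C)O[Si](C)(C)C(C)(C)C)C[C@@H]1O[C@@]1(C)CC/C=C(\C)CC/C=C(\C)CO | intermediate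
9 | (E)-allylic bromide (C13–Br) | CCOC(=O)[C@@H]([C@@H](C)O[Si](C)(C)C(C)(C)C)C[C@@H]1O[C@@]1(C)CC/C=C(\C)CC/C=C(\C)CBr | intermediate
10 | (2R,3R)-bromo aldehyde (C14 aldehyde) | O=C[C@@H]([C@@H](C)O[Si](C)(C)C(C)(C)C)C[C@@H]1O[C@@]1(C)CC/C=C(\C)CC/C=C(\C)CBr | intermediate
11 | S-allyl tetrahydrothiophenium bromide of 10 | O=C[C@@H]([C@@H](C)O[Si](C)(C)C(C)(C)C)C[C@@H]1O[C@@]1(C)CC/C=C(\C)CC/C=C(\C)C[S+]2CCCC2.[Br-] | intermediate
12 | allylic sulfonium ylide (carbanion at C13) | O=C[C@@H]([C@@H](C)O[Si](C)(C)C(C)(C)C)C[C@@H]1O[C@@]1(C)CC/C=C(\C)CC/C=C(\C)[CH-][S+]2CCCC2 | intermediate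
13 | (1S,3S,4S,7E,11E,13S,14S,15R)-15-(TBSO)-3,4:13,14-diepoxy-16-norcembra-7,11-diene | C[C@@H](O[Si](C)(C)C(C)(C)C)[C@H]1C[C@@H]2O[C@@]2(C)CC/C=C(\C)CC/C=C(\C)[C@@H]3O[C@H]31 | intermediate
14 | (1R,3S,4S,7E,11E,13S,14S,15R)-3,4:13,14-diepoxy-16-norcembra-7,11-dien-15-ol | C[C@@H](O)[C@H]1C[C@@H]2O[C@@]2(C)CC/C=C(\C)CC/C=C(\C)[C@@H]3O[C@H]31 | intermediate
15 | (1S,3S,4S,7E,11E,13S,14S)-3,4:13,14-diepoxy-16-norcembra-7,11-dien-15-one | CC(=O)[C@H]1C[C@@H]2O[C@@]2(C)CC/C=C(\C)CC/C=C(\C)[C@@H]3O[C@H]31 | intermediate
16 | (E)-2,4,6-triisopropylbenzenesulfonylhydrazone of 15 | C/C(=N\NS(=O)(=O)c4c(C(C)C)cc(C(C)C)cc4C(C)C)[C@H]1C[C@@H]2O[C@@]2(C)CC/C=C(\C)CC/C=C(\C)[C@@H]3O[C@H]31 | intermediate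
17 | N,C17-dilithio dianion of 16 | [Li]C/C(=N\N([Li])S(=O)(=O)c4c(C(C)C)cc(C(C)C)cc4C(C)C)[C@H]1C[C@@H]2O[C@@]2(C)CC/C=C(\C)CC/C=C(\C)[C@@H]3O[C@H]31 | intermediate
18 | C15 vinyllithium | C=C([Li])[C@H]1C[C@@H]2O[C@@]2(C)CC/C=C(\C)CC/C=C(\C)[C@@H]3O[C@H]31 | intermediate
19 | lithium 2-substituted acrylate (C16 carboxylate) | C=C(C(=O)[O-])[C@H]1C[C@@H]2O[C@@]2(C)CC/C=C(\C)CC/C=C(\C)[C@@H]3O[C@H]31.[Li+] | intermediate
20 | (1R,3S,4S,7E,11E,13S,14R)-3,4-epoxy-13-hydroxycembra-7,11,15(17)-trien-16,14-olide | C=C1C(=O)O[C@@H]2[C@@H]1C[C@@H]3O[C@@]3(C)CC/C=C(\C)CC/C=C(\C)[C@@H]2O | intermediate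
21 | (1R,3S,4R,7E,11E,13S,14R)-3,4,13-trihydroxycembra-7,11,15(17)-trien-16,14-olide | C=C1C(=O)O[C@@H]2[C@@H]1C[C@H](O)[C@](C)(O)CC/C=C(\C)CC/C=C(\C)[C@@H]2O | intermediate
22 | Crassocolide B | C=C1C(=O)O[C@@H]2[C@@H]1C[C@H](OC(C)=O)[C@](C)(O)CC/C=C(\C)CC/C=C(\C)[C@@H]2OC(C)=O | target

Total step count: 14. Longest linear sequence: 14 steps (from 1).

Steps most likely to fail

1. Step 8 (labelled step). Ring closure may lose to oligomerisation. The carbonate may enolise the aldehyde or trigger β-elimination of the silyloxy group before the ylide reacts. Betaine formation may also show poor trans or facial selectivity.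
Fallback with known chemistry, setting out from 8 and coming back at 13: exhaustive DIBAL-H reduction of the ester gives the acyclic C13,C14-diol F1. Double Swern oxidation then gives the enal-aldehyde F2. A low-valent titanium (McMurry-type) pinacol macrocyclisation run at the pinacol stage, a ring closure known for the C13–C14 bond of cembranoids, should give the threo macrocyclic (13S,14S)-diol F3. The stereospecific sequence trimethyl orthoacetate/PPTS, acetyl bromide, K2CO3/MeOH (double inversion at one carbon, net retention) converts it into 13.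

2. Step 12 (key step). The warm-up needed for loss of sulfinate and N2 exposes the vinyl epoxide to organolithium species (oxirane α-deprotonation, SN2' addition). The hydrazone nitrogen anion may cyclise onto C14. The carboxylate may open the epoxide at allylic C13 or reach the 3,4-epoxide.
Fallback, setting out from 15 and coming back at 20: condensation with hydrazine hydrate gives the hydrazone of 15 F4. Iodine with tetramethylguanidine (Barton vinyl iodide synthesis) gives the C15 vinyl iodide F5. Iodine–lithium exchange with t-BuLi at −78 °C needs no warm-up; CO2 and the same heating of the carboxylate in THF–DMF then deliver 20.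

3. Step 3. The SN2 displacement at the β-oxygenated primary iodide may be slower than proton transfer and decay of the dianion. The product alkoxide may also attack the epoxide on warming.
Fallback, setting out from 4 and coming back at 6: Fráter–Seebach alkylation with commercial (2E,6E)-farnesyl bromide, a reactive allylic electrophile, gives the farnesylated hydroxy ester F6. A hydroxyl-directed asymmetric epoxidation of this bishomoallylic alcohol (hafnium(IV)–chiral bishydroxamic acid catalyst, cumene hydroperoxide, ligand enantiomer chosen for the 3S,4S face) then oxidises only the proximal C3=C4 alkene and gives 6.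

Further compounds
F1 | step 8 | acyclic C13,C14-diol | OC[C@@H]([C@@H](C)O[Si](C)(C)C(C)(C)C)C[C@@H]1O[C@@]1(C)CC/C=C(\C)CC/C=C(\C)CO
F2 | step 8 | enal-aldehyde | O=C[C@@H]([C@@H](C)O[Si](C)(C)C(C)(C)C)C[C@@H]1O[C@@]1(C)CC/C=C(\C)CC/C=C(\C)C=O
F3 | step 8 | macrocyclic (13S,14S)-diol | C[C@@H](O[Si](C)(C)C(C)(C)C)[C@H]1C[C@@H]2O[C@@]2(C)CC/C=C(\C)CC/C=C(\C)[C@H](O)[C@H]1O
F4 | step 12 | hydrazone of 15 | C/C(=N\N)[C@H]1C[C@@H]2O[C@@]2(C)CC/C=C(\C)CC/C=C(\C)[C@@H]3O[C@H]31
F5 | step 12 | C15 vinyl iodide | C=C(I)[C@H]1C[C@@H]2O[C@@]2(C)CC/C=C(\C)CC/C=C(\C)[C@@H]3O[C@H]31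
F6 | step 3 | farnesylated hydroxy ester | CCOC(=O)[C@@H]([C@@H](C)O)C/C=C(\C)CC/C=C(\C)CCC=C(C)C
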